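The route cuts the three-carbon bridge C9–C11–C12 of the bicyclo[3.2.1]octane (rings C and D) away from both bridgeheads, C8 and C13. The 15-hydroxy-16-methylene unit of ring D is read as a 15,16-diketone whose two α-carbons are exactly these bridgeheads. In the key step a cyclopentane-1,2-dione (diosphenol) attached to C6 adds through C8 to C9 of an enal attached to C10 (Michael addition that closes ring B and creates the quaternary C8); the dione then closes ring C by aldol addition of C13 to C12. The precursor is ring A alone, carrying the C19 and C20 esters, the enal arm on C10 and the dione-bearing C6–C7 arm on C5.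

Key step: step 12

Remark: atom labels C1–C20 follow gibberellane numbering and α is the face of ring A that carries C19 and C20. 3,3-Dimethoxypropanal is taken as a purchasable reagent. Centres that are destroyed or equilibrated later (C9 before step 12, C12 in 27, C6 from step 10 to step 16, C8 and C15 in 22) are carried as mixtures and left undefined in the SMILES.

Step 1
Reactants: 1 tert-butyl(but-3-en-1-yloxy)dimethylsilane; 2 (E)-but-2-enal
Product: 3 (E)-5-[(tert-butyldimethylsilyl)oxy]pent-2-enal
Conditions: second-generation Hoveyda–Grubbs catalyst RuCl2(H2IMes)(=CH-C6H4-2-O-i-Pr) (2 mol%), 2 (3 equiv), CH2Cl2, 40 °C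
Reagents that add atoms: none
Why: Olefin cross-metathesis of the terminal alkene with excess enal should give the (E)-enal, the exchange being driven by loss of the volatile alkene.

Step 2
Reactants: 4 dimethyl malonate; 5 prop-2-enal
Product: 6 dimethyl 2-(3-oxopropyl)malonate
Conditions: NaOMe (5 mol%), 4 (3 equiv), MeOH, 0 °C
Reagents that add atoms: none
Why: Base-catalysed Michael addition of the malonate to acrolein, with excess malonate to suppress double addition.

Step 3
Reactants: 3 (E)-5-[(tert-butyldimethylsilyl)oxy]pent-2-enal; 6 dimethyl 2-(3-oxopropyl)malonate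
Product: 8 dimethyl (2S)-2-[2-(tert-butyldimethylsilyloxy)ethyl]-3-formylcyclohex-3-ene-1,1-dicarboxylate, via aldol adduct 7 (not isolated)
Conditions: (R)-2-[diphenyl(trimethylsilyloxy)methyl]pyrrolidine (20 mol%), PhCO2H (20 mol%), CH2Cl2, 25 °C
Reagents that add atoms: none
Why: Iminium–enamine organocascade (Michael addition then intramolecular aldol condensation): the malonate carbon (C4) adds to the β-carbon (C5) of the iminium ion on the face left open by the diphenyl(silyloxy)methyl group of the (R)-catalyst, which is expected to give the (S) configuration at C5, and the catalyst-bound enamine (C10) then closes ring A on the pendant aldehyde (C1) before water is lost.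

Step 4
Reactants: 8 dimethyl (2S)-2-[2-(tert-butyldimethylsilyloxy)ethyl]-3-formylcyclohex-3-ene-1,1-dicarboxylate
Product: 10 unsaturated bicyclic lactone, dimethyl (4aS)-1-oxo-3,4,6,7-tetrahydro-1H-isochromene-5,5(4aH)-dicarboxylate, via lactol 9 (not isolated)
Conditions: HF·pyridine, THF, 0 → 25 °C; then MnO2 (15 equiv), CH2Cl2, 25 °C
Reagents that add atoms: none
Why: Desilylation lets the C7 hydroxyl close on the conjugated aldehyde C20 as a six-membered allylic lactol, which MnO2 should oxidise to the α,β-unsaturated δ-lactone (lactol oxidation), tying C20 and C6 cis on ring A.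

Step 5
Reactants: 10 unsaturated bicyclic lactone; 11 3,3-dimethoxypropanal
Product: 14 cis-fused pivalate lactone, dimethyl (4aS,8aS)-8a-[3,3-dimethoxy-1-(pivaloyloxy)propyl]-1-oxooctahydro-1H-isochromene-5,5-dicarboxylate (C9 epimers), via lithium lactone enolate 12 (not isolated), via lithium aldolate 13 (not isolated)
Conditions: LiBH(s-Bu)3 (1.05 equiv), THF, −78 °C; then 11 (1.5 equiv), −78 °C; then t-BuCOCl (2 equiv), DMAP (10 mol%), −78 → 0 °C
Reagents that add atoms: pivaloyl chloride CC(C)(C)C(=O)Cl
Why: Conjugate reduction–aldol sequence in which 1,4-hydride delivery gives the ring-fusion lactone enolate, which should add to the aldehyde on the face syn to H5 (giving the cis-fused lactone as in angular alkylations of such bicyclic enolates) so that C9 ends trans to C6 on ring A, while acylation of the aldolate blocks retro-aldol cleavage.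

Step 6
Reactants: 14 cis-fused pivalate lactone
Product: 15 monoester lactone (14 with one C4 methoxycarbonyl replaced by H; C4 and C9 epimers)
Conditions: LiCl (2 equiv), H2O (2 equiv), DMSO, 150 °C
Reagents that add atoms: none
Why: Krapcho dealkoxycarbonylation removes one ester of the geminal C4 diester and should leave lactone, pivalate and acetal untouched; the C4 configuration is irrelevant because C4 is re-enolised in step 7.

Step 7
Reactants: 15 monoester lactone
Product: 16 C4-methylated lactone (methyl on C4 trans to C6, C19 ester cis to C6; C9 epimers)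
Conditions: LiN(i-Pr)2 (1.1 equiv), THF, −78 °C; then MeI (3 equiv), −78 → −20 °C
Reagents that add atoms: iodomethane CI
Why: Alkylation of the only enolisable position (the C4 ester enolate) is expected from the equatorial direction opposite the axial lactone carbonyl C20 on C10, that is trans to C6, as in C4 methylations of diterpenoid acid precursors, which places the methyl β and the C19 ester α.

Step 8
Reactants: 16 C4-methylated lactone
Product: 18 hydroxy diester, dimethyl 1-[3,3-dimethoxy-1-(pivaloyloxy)propyl]-2-(2-hydroxyethyl)-3-methylcyclohexane-1,3-dicarboxylate (both esters and the hydroxyethyl group α), via lithium carboxylate 17 (not isolated)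
Conditions: LiOH·H2O (1.5 equiv), THF/H2O, 40 °C; evaporation; then MeI (3 equiv), DMF, 25 °C
Reagents that add atoms: lithium hydroxide [Li+].[OH-]; iodomethane CI
Why: Saponification of the δ-lactone (the hindered methyl ester and the pivalate should survive) and SN2 O-methylation of the carboxylate give the C20 methyl ester and the free C7 hydroxyl.

Step 9
Reactants: 18 hydroxy diester
Product: 19 triester (18 with the hydroxyethyl group oxidised to CH2CO2Me, C6–C7)
Conditions: pyridinium dichromate (C5H5NH)2Cr2O7 (6 equiv), MeOH (6 equiv), DMF, 25 °C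
Reagents that add atoms: methanol CO
Why: Chromium oxidation of the primary alcohol in the presence of methanol runs through the aldehyde and its hemiacetal to the methyl ester in one operation, which makes C6 the only enolisable carbon.

Step 10
Reactants: 19 triester; 20 cyclopent-2-en-1-one
Product: 22 acyloin (19 carrying a 2-hydroxy-3-oxocyclopentyl group on C6; mixture at C6, C8, C15), via lithium ketone enolate 21 (not isolated)
Conditions: LiN(i-Pr)2 (1.05 equiv), THF, −78 °C; 20 (1.2 equiv), −78 → −40 °C; then 2-(phenylsulfonyl)-3-phenyloxaziridine (1.5 equiv), −78 °C; then AcOH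
Reagents that add atoms: 2-(phenylsulfonyl)-3-phenyloxaziridine O=S(=O)(N1OC1c1ccccc1)c1ccccc1
Why: Michael addition of the C6 ester enolate to the enone forms the C6–C8 bond and the regiodefined cyclopentanone enolate is then hydroxylated at C15 (enolate oxidation), installing ring D as its acyloin.

Step 11
Reactants: 22 acyloin
Product: 23 diosphenol (ring D as cyclopentane-1,2-dione enol, C8=C15, on C6; C6 and C9 epimers)
Conditions: Dess–Martin periodinane (1.5 equiv), CH2Cl2, 25 °C
Reagents that add atoms: none
Why: Oxidation of the acyloin gives the 1,2-dione, which should rest as the enol toward the substituted carbon and so turns C8 into an acidic, soft carbon nucleophile.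

Step 12
Reactants: 23 diosphenol
Product: 27 tetracyclic aldol (trimethyl ester with 15,16-dione and 12-hydroxyl; rings A–D complete), via β-pivaloyloxy aldehyde 24 (not isolated), via enal 25 (not isolated), via Michael adduct 26 (not isolated)
Conditions: 1 M HCl, THF/H2O (4:1), 25 °C; evaporation; then DBU (3 equiv), MeCN, 25 → 60 °C
Reagents that add atoms: water O
Why: Aqueous acid unmasks the C12 aldehyde and DBU triggers E1cB loss of pivalate to the (E)-enal, whose β-carbon C9 is attacked by C8 of the diosphenolate in a 5-exo-trig Michael addition that closes ring B and creates the quaternary C8, after which the regenerated dione enolises toward C13 and adds to the C12 aldehyde in a 6-(enolexo)-exo-trig aldol that closes ring C and completes the bicyclo[3.2.1]octane. The closest known reaction types are Michael additions of cyclic 1,2-diones to enals and Michael–aldol annulations of such diones to bicyclo[3.2.1]octanes. C9 should be set by the trans-fused envelope of ring B on the chair of ring A, in which the enal double bond eclipses the axial C10 ester so that C11 lies on the C20 face and H9 on the H5 face. C8 should be set in the same open transition state, where the diosphenolate oxygen on C15 turns away from the developing C11–C12 enolate (charge repulsion) and so leaves C14 next to C11 and C15 next to H9, a preference that reversible conjugate addition under DBU can reinforce; C13 then follows from the bridging geometry and C12 is removed in step 13. The step needs C- rather than O-alkylation and this aldol rather than closure of the aldehyde enolate on a ring D carbonyl; the first is secured by the five-membered ring, the second by the far higher acidity of the dione and by reversibility, the β-hydroxy ketone being a sink that cannot dehydrate because C13 would become a bridgehead alkene carbon.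

Step 13
Reactants: 27 tetracyclic aldol
Product: 28 11-ene 15,16-dione
Conditions: methyl N-(triethylammoniosulfonyl)carbamate (Burgess reagent, 2 equiv), toluene, 80 °C
Reagents that add atoms: none
Why: Syn-elimination of the sulfamate formed at the C12 hydroxyl (Burgess dehydration) can only run toward C11, because a C12=C13 alkene would be a bridgehead olefin.

Step 14
Reactants: 28 11-ene 15,16-dione
Product: 29 saturated 15,16-dione
Conditions: H2 (1 atm), RhCl(PPh3)3 (5 mol%), benzene/EtOH (1:1), 25 °C
Reagents that add atoms: none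
Why: Homogeneous hydrogenation should saturate the cis-disubstituted C11=C12 alkene without touching the non-enolisable dione or the esters.

Step 15
Reactants: 29 saturated 15,16-dione
Product: 30 15-oxo-16-methylene triester (enone)
Conditions: Ph3PCH3Br (1.2 equiv), KN(SiMe3)2 (1.15 equiv), THF, 0 °C; then 29, −78 → 0 °C
Reagents that add atoms: methyltriphenylphosphonium bromide C[P+](c1ccccc1)(c1ccccc1)c1ccccc1.[Br-]
Why: Wittig methylenation is expected at C16, the carbonyl next to the tertiary bridgehead C13, rather than at C15, which is shielded by the quaternary C8 and ring B.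

Step 16
Reactants: 30 15-oxo-16-methylene triester
Product: 31 target trimethyl ester as a mixture of C6 epimers (trimethyl 15-hydroxygibberell-16-ene-7,19,20-trioate)
Conditions: NaBH4 (1.2 equiv), CeCl3·7H2O (1.2 equiv), MeOH, −78 °C
Reagents that add atoms: none
Why: Luche 1,2-reduction in which hydride should reach C15 from the exo face (the side of the one-carbon bridge C14), away from the axial hydrogen on C11, so that the hydroxyl ends syn to the C9–C11–C12 bridge as in the target.

Step 17
Reactants: 31 target trimethyl ester, C6 epimer mixture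
Product: 32 target trimethyl ester with the natural C6 configuration
Conditions: NaOMe (0.5 equiv), MeOH, 50 °C
Reagents that add atoms: none
Why: Methoxide-mediated epimerisation of the only enolisable ester should converge the C6 epimers on the more stable isomer with C7 trans to C4 on ring B; the 15-hydroxyl lies on the face of ring D opposite to C6 and so cannot lactonise onto C7.

Step 18
Reactants: 32 target trimethyl ester
Product: 33 target triacid, 15-hydroxygibberell-16-ene-7,19,20-trioic acid
Conditions: NaSEt (12 equiv), DMF, 100 °C; then H2O, 1 M HCl to pH 3, 0 °C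
Reagents that add atoms: none
Why: Thiolate SN2 demethylation should cleave all three methyl esters, including the hindered C19 and C20 esters that resist saponification, without affecting the allylic alcohol or the exocyclic alkene.

**Compound list**

1 | tert-butyl(but-3-en-1-yloxy)dimethylsilane | C=CCCO[Si](C)(C)C(C)(C)C | starting material
2 | (E)-but-2-enal | C/C=C/C=O | starting material
3 | (E)-5-[(tert-butyldimethylsilyl)oxy]pent-2-enal | O=C/C=C/CCO[Si](C)(C)C(C)(C)C | intermediate
4 | dimethyl malonate | COC(=O)CC(=O)OC | starting material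
5 | prop-2-enal (acrolein) | C=CC=O | starting material
6 | dimethyl 2-(3-oxopropyl)malonate | COC(=O)C(CCC=O)C(=O)OC | intermediate
7 | aldol adduct, dimethyl (2S)-2-[2-(tert-butyldimethylsilyloxy)ethyl]-3-formyl-4-hydroxycyclohexane-1,1-dicarboxylate (ring C3 and C4 undefined) | O=CC1C(O)CCC(C(=O)OC)(C(=O)OC)[C@H]1CCO[Si](C)(C)C(C)(C)C | intermediate
8 | dimethyl (2S)-2-[2-(tert-butyldimethylsilyloxy)ethyl]-3-formylcyclohex-3-ene-1,1-dicarboxylate (geminal diester at C4, CHO = C20, C1=C10) | O=CC1=CCCC(C(=O)OC)(C(=O)OC)[C@H]1CCO[Si](C)(C)C(C)(C)C | intermediate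
9 | lactol, dimethyl (4aS)-1-hydroxy-3,4,6,7-tetrahydro-1H-isochromene-5,5(4aH)-dicarboxylate | OC1OCC[C@H]2C1=CCCC2(C(=O)OC)C(=O)OC | intermediate
10 | unsaturated lactone, dimethyl (4aS)-1-oxo-3,4,6,7-tetrahydro-1H-isochromene-5,5(4aH)-dicarboxylate (C20 lactone on O7) | O=C1OCC[C@H]2C1=CCCC2(C(=O)OC)C(=O)OC | intermediate
11 | 3,3-dimethoxypropanal | COC(OC)CC=O | starting material
12 | lithium enolate of the saturated lactone (C10=C20, O-lithiated) | [Li]OC1=C2CCCC(C(=O)OC)(C(=O)OC)[C@H]2CCO1 | intermediate
13 | lithium aldolate (C10 quaternary, lithium alkoxide on C9) | O=C1OCC[C@H]2[C@]1(C(O[Li])CC(OC)OC)CCCC2(C(=O)OC)C(=O)OC | intermediate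
14 | cis-fused pivalate lactone, dimethyl (4aS,8aS)-8a-[3,3-dimethoxy-1-(pivaloyloxy)propyl]-1-oxooctahydro-1H-isochromene-5,5-dicarboxylate (C9 epimers) | O=C1OCC[C@H]2[C@]1(C(OC(=O)C(C)(C)C)CC(OC)OC)CCCC2(C(=O)OC)C(=O)OC | intermediate
15 | monoester lactone (one ester on C4; C4 and C9 epimers) | O=C1OCC[C@H]2[C@]1(C(OC(=O)C(C)(C)C)CC(OC)OC)CCCC2C(=O)OC | intermediate
16 | C4-methylated lactone (methyl β, C19 ester α; C9 epimers) | O=C1OCC[C@H]2[C@]1(C(OC(=O)C(C)(C)C)CC(OC)OC)CCC[C@@]2(C)C(=O)OC | intermediate
17 | lithium C20 carboxylate of the opened lactone | COC(OC)CC(OC(=O)C(C)(C)C)[C@]1(C(=O)O[Li])CCC[C@@](C)(C(=O)OC)[C@H]1CCO | intermediate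
18 | hydroxy diester, dimethyl 1-[3,3-dimethoxy-1-(pivaloyloxy)propyl]-2-(2-hydroxyethyl)-3-methylcyclohexane-1,3-dicarboxylate (esters and hydroxyethyl α) | COC(OC)CC(OC(=O)C(C)(C)C)[C@]1(C(=O)OC)CCC[C@@](C)(C(=O)OC)[C@H]1CCO | intermediate
19 | triester (C6H2–C7O2Me on C5) | COC(OC)CC(OC(=O)C(C)(C)C)[C@]1(C(=O)OC)CCC[C@@](C)(C(=O)OC)[C@H]1CC(=O)OC | intermediate
20 | cyclopent-2-en-1-one | O=C1C=CCC1 | starting material
21 | lithium enolate of the Michael adduct (C15=C16, O-lithiated) | COC(OC)CC(OC(=O)C(C)(C)C)[C@]1(C(=O)OC)CCC[C@@](C)(C(=O)OC)[C@H]1C(C(=O)OC)C1CCC(O[Li])=C1 | intermediate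
22 | acyloin (2-hydroxy-3-oxocyclopentyl on C6) | COC(OC)CC(OC(=O)C(C)(C)C)[C@]1(C(=O)OC)CCC[C@@](C)(C(=O)OC)[C@H]1C(C(=O)OC)C1CCC(=O)C1O | intermediate
23 | diosphenol (2-hydroxy-3-oxocyclopent-1-enyl on C6) | COC(OC)CC(OC(=O)C(C)(C)C)[C@]1(C(=O)OC)CCC[C@@](C)(C(=O)OC)[C@H]1C(C(=O)OC)C1=C(O)C(=O)CC1 | intermediate
24 | β-pivaloyloxy aldehyde (free C12 aldehyde) | O=CCC(OC(=O)C(C)(C)C)[C@]1(C(=O)OC)CCC[C@@](C)(C(=O)OC)[C@H]1C(C(=O)OC)C1=C(O)C(=O)CC1 | intermediate
25 | (E)-enal (C9=C11–C12HO on C10, diosphenol on C6) | O=C/C=C/[C@]1(C(=O)OC)CCC[C@@](C)(C(=O)OC)[C@H]1C(C(=O)OC)C1=C(O)C(=O)CC1 | intermediate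
26 | Michael adduct (ring B closed, C8 spiro to the cyclopentane-1,2-dione, CH2CHO on C9) | O=CC[C@H]1[C@]2(C(=O)OC)CCC[C@@](C)(C(=O)OC)[C@H]2C(C(=O)OC)[C@@]13CCC(=O)C3=O | intermediate
27 | tetracyclic aldol (12-hydroxy-15,16-dione trimethyl ester; C12 and C6 epimers) | O=C1[C@@H]2C(O)C[C@H]3[C@]4(C(=O)OC)CCC[C@@](C)(C(=O)OC)[C@H]4C(C(=O)OC)[C@]3(C2)C1=O | intermediate
28 | 11-ene 15,16-dione trimethyl ester | O=C1[C@@H]2C=C[C@H]3[C@]4(C(=O)OC)CCC[C@@](C)(C(=O)OC)[C@H]4C(C(=O)OC)[C@]3(C2)C1=O | intermediate
29 | saturated 15,16-dione trimethyl ester | O=C1[C@@H]2CC[C@H]3[C@]4(C(=O)OC)CCC[C@@](C)(C(=O)OC)[C@H]4C(C(=O)OC)[C@]3(C2)C1=O | intermediate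
30 | 15-oxo-16-methylene trimethyl ester | C=C1[C@@H]2CC[C@H]3[C@]4(C(=O)OC)CCC[C@@](C)(C(=O)OC)[C@H]4C(C(=O)OC)[C@]3(C2)C1=O | intermediate
31 | target trimethyl ester as a mixture of C6 epimers (trimethyl 15-hydroxygibberell-16-ene-7,19,20-trioate, hydroxyl syn to the C9–C11–C12 bridge) | C=C1[C@@H]2CC[C@H]3[C@]4(C(=O)OC)CCC[C@@](C)(C(=O)OC)[C@H]4C(C(=O)OC)[C@]3(C2)[C@@H]1O | intermediate
32 | target trimethyl ester with the natural C6 configuration (C7 trans to C4 on ring B) | C=C1[C@@H]2CC[C@H]3[C@]4(C(=O)OC)CCC[C@@](C)(C(=O)OC)[C@H]4[C@H](C(=O)OC)[C@]3(C2)[C@@H]1O | intermediate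
33 | target triacid, 15-hydroxygibberell-16-ene-7,19,20-trioic acid of the natural gibberellin series (15-hydroxyl syn to the C9–C11–C12 bridge) | C=C1[C@@H]2CC[C@H]3[C@]4(C(=O)O)CCC[C@@](C)(C(=O)O)[C@H]4[C@H](C(=O)O)[C@]3(C2)[C@@H]1O | target

**Totals.** Total step count: 18. Longest linear sequence: 17 steps (steps 1 and 3–18; step 2 prepares the coupling partner 6).

**Steps most likely to fail**

Risk 1, step 12. The Michael addition may show poor facial control at C8 or C9, or the cascade may stop after conjugate addition, with the aldehyde enolate closing on a ring D carbonyl instead. The fallback sets out from 23 and returns at 27. Compound 23 would be hydrolysed (1 M HCl) and the pivalate eliminated with Et3N so that enal 25 is isolated. Me3SiOTf/Et3N would then convert the diosphenol into the 2,3-bis(trimethylsilyloxy)cyclopenta-1,3-diene F1. A Lewis-acid Mukaiyama–Michael addition (Me3SiOTf 10 mol%, CH2Cl2, −78 °C, aqueous HCl work-up), running through an open transition state, would give 26 as an isolated compound. The aldol closure to 27 would then be run on its own (K2CO3, MeOH, 0 °C).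

Risk 2, step 7. Methylation may occur from the wrong face of the C4 enolate if the chair with the C10 side chain axial takes part, giving the C4 epimer. The fallback sets out from 15 and returns at 18, and moves the lactone so that C4 becomes a ring-fusion carbon. LiOH then MeI would give, via the lithium carboxylate F2, the hydroxy diester F3. Mild acid-catalysed lactonisation (pyridinium p-toluenesulfonate 10 mol%, benzene, 80 °C) on the less hindered C19 ester would give the C19 lactone F4. Alkylation of its enolate (LiN(i-Pr)2, MeI) is then expected to give the cis ring fusion (C19 cis to C6), that is the methylated C19 lactone F5. LiOH then MeI, via the lithium carboxylate F6, returns 18.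

Risk 3, step 10. The ester enolate may add 1,2 to the enone, proton transfer may scramble the enolates, or the hydroxylation may be incomplete. The fallback sets out from 19 and returns at 23. Alkylation of the C6 enolate (LiN(i-Pr)2, THF/DMPU, −78 °C) with 3-bromocyclopentene would give the cyclopentenyl ester F7. Dihydroxylation (OsO4 2 mol%, N-methylmorpholine N-oxide, acetone/H2O) would give the diol F8. Double Swern oxidation ((COCl)2, DMSO, Et3N, −78 °C) would give 23.

**Further compounds**

F1 | step 12 | 2,3-bis(trimethylsilyloxy)cyclopenta-1,3-diene derived from enal 25 | O=C/C=C/[C@]1(C(=O)OC)CCC[C@@](C)(C(=O)OC)[C@H]1C(C(=O)OC)C1=C(O[Si](C)(C)C)C(O[Si](C)(C)C)=CC1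
F2 | step 7 | lithium C20 carboxylate from 15 | COC(OC)CC(OC(=O)C(C)(C)C)[C@]1(C(=O)O[Li])CCCC(C(=O)OC)[C@H]1CCO
F3 | step 7 | hydroxy diester with C4–H | COC(OC)CC(OC(=O)C(C)(C)C)[C@]1(C(=O)OC)CCCC(C(=O)OC)[C@H]1CCO
F4 | step 7 | C19 lactone (C19 carbonyl closed on O7, C20 methyl ester) | O=C1OCC[C@@H]2C1CCC[C@@]2(C(=O)OC)C(OC(=O)C(C)(C)C)CC(OC)OC
F5 | step 7 | methylated C19 lactone (cis ring fusion) | O=C1OCC[C@@H]2[C@@]1(C)CCC[C@@]2(C(=O)OC)C(OC(=O)C(C)(C)C)CC(OC)OC
F6 | step 7 | lithium C19 carboxylate from F5 | COC(OC)CC(OC(=O)C(C)(C)C)[C@]1(C(=O)OC)CCC[C@@](C)(C(=O)O[Li])[C@H]1CCO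
F7 | step 10 | cyclopent-2-enyl ester (19 alkylated at C6) | COC(OC)CC(OC(=O)C(C)(C)C)[C@]1(C(=O)OC)CCC[C@@](C)(C(=O)OC)[C@H]1C(C(=O)OC)C1C=CCC1
F8 | step 10 | cyclopentane-1,2-diol from F7 | COC(OC)CC(OC(=O)C(C)(C)C)[C@]1(C(=O)OC)CCC[C@@](C)(C(=O)OC)[C@H]1C(C(=O)OC)C1C(O)C(O)CC1
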